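**Assumption:** the target SMILES describes an achiral meso compound (2,3-trans, 3,4-cis, 4,5-trans, mirror plane through the ring O), so "single enantiomer" is read as this single diastereomer and no absolute induction is needed.

## Retrosynthetic overview

1. Oxolane 12 ⇒ cyclobutane 10 by oxidative ring expansion: O is inserted into the doubly benzylic C–C bond, which forms both C–O bonds and sets C2/C5, while C3/C4 are carried over.
2. Cyclobutane 10 ⇒ strapped bis-chalcone 8 by intramolecular head-to-head [2+2], which sets the cis-diaroyl unit; the strap is then cut.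
3. Bis-chalcone 8 ⇒ dialdehyde 7 + 2 × ketone 3 (double Claisen–Schmidt).
4. Dialdehyde 7 ⇒ 4-bromophenol (Si strap, Br/Li exchange, DMF); ketone 3 ⇒ resorcinol + acetic acid.
5. Ring order: cyclobutane first, oxolane last; all benzene rings are bought.

## Route

Step 1
Reactants: 1 resorcinol; 2 acetic acid
Product: 3 1-(2,4-dihydroxyphenyl)ethan-1-one
Conditions: ZnCl2 (1.2 equiv), AcOH (neat), 140 °C
Reagents that add atoms: none
Why: Nencki reaction (ZnCl2-promoted Friedel–Crafts C-acylation of resorcinol), the classical resacetophenone preparation; acylation occurs at C4, ortho/para to the two hydroxyls, and no stereocentre is formed.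

Step 2
Reactants: 4 4-bromophenol (2 equiv)
Product: 5 bis(4-bromophenoxy)di-tert-butylsilane
Conditions: tBu2Si(OTf)2 (0.5 equiv), 2,6-lutidine, CH2Cl2, 0 °C → rt
Reagents that add atoms: di-tert-butylsilyl bis(trifluoromethanesulfonate) CC(C)(C)[Si](OS(=O)(=O)C(F)(F)F)(OS(=O)(=O)C(F)(F)F)C(C)(C)C
Why: O-silylation of a phenol with a silyl bis-triflate; the hindered tBu2Si unit masks both phenols and is the three-atom O–Si–O strap that later holds the two styryl arms face to face.

Step 3
Reactants: 5 bis(4-bromophenoxy)di-tert-butylsilane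
Product: 7 4,4'-[(di-tert-butylsilanediyl)bis(oxy)]dibenzaldehyde, via dilithio silane 6 (not isolated)
Conditions: n-BuLi (2.1 equiv), THF, −78 °C; DMF, −78 → 0 °C; aq. NH4Cl
Reagents that add atoms: N,N-dimethylformamide CN(C)C=O
Why: Bromine–lithium exchange followed by Bouveault formylation; the aryllithium sits para to the hindered silyl ether, so neither retro-Brook migration nor attack at silicon competes at −78 °C.

Step 4
Reactants: 7 4,4'-[(di-tert-butylsilanediyl)bis(oxy)]dibenzaldehyde; 3 1-(2,4-dihydroxyphenyl)ethan-1-one (2.2 equiv)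
Product: 8 (2E,2'E)-3,3'-{[(di-tert-butylsilanediyl)bis(oxy)]di-4,1-phenylene}bis[1-(2,4-dihydroxyphenyl)prop-2-en-1-one]
Conditions: HCl (4 M in dioxane), EtOH, 0 °C → rt
Reagents that add atoms: none
Why: Acid-catalysed Claisen–Schmidt condensation (crossed aldol then dehydration), the standard protecting-group-free entry to polyhydroxychalcones; aryl silyl ethers tolerate acid far better than base, and the conjugated E-alkenes form under thermodynamic control.

Step 5
Reactants: 8 strapped bis-chalcone
Product: 10 [(1R,2S,3R,4S)-3,4-bis(4-hydroxyphenyl)cyclobutane-1,2-diyl]bis[(2,4-dihydroxyphenyl)methanone], via silylene-bridged cyclobutane 9 (not isolated)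
Conditions: Ru(bpy)3(PF6)2 (2.5 mol%), Sc(OTf)3 (20 mol%), MeCN (5 mM), blue LEDs, rt; then HF·pyridine, THF, 0 °C
Reagents that add atoms: none
Why: Intramolecular [2+2] photocycloaddition of the Sc-chelated 2'-hydroxychalcone by triplet energy transfer, then fluoride cleavage of the aryl silyl ether; the short strap allows only the head-to-head syn adduct (aryls cis), each enone keeps its aryl/aroyl trans relationship, and the two aroyl groups therefore end up cis to each other (meso cyclobutane).

Step 6
Reactants: 10 meso cyclobutane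
Product: 12 [(2R,3R,4S,5S)-2,5-bis(4-hydroxyphenyl)oxolane-3,4-diyl]bis[(2,4-dihydroxyphenyl)methanone], via bis-quinone methide 11 (not isolated)
Conditions: PhI(OAc)2 (1.05 equiv), HFIP/H2O 9:1, 0 °C → rt
Reagents that add atoms: water O
Why: Proposed new method: oxidative ring expansion of a 1,2-bis(4-hydroxyphenyl)cyclobutane by formal O-atom insertion, in which two-electron oxidation of one p-hydroxyphenyl ring at iodine(III) is relayed through the strained, doubly benzylic C–C bond to the second phenol (Grob-type fragmentation, non-pericyclic) to give meso bis-p-quinone methide 11, and 1,6-addition of water followed by 1,6-addition of the new benzylic hydroxyl closes the oxolane; C3/C4 are not touched and stay cis, while the p-hydroxybenzylic C2/C5 centres form reversibly in HFIP and settle with each aryl trans to its neighbouring aroyl (hence cis to each other); the closest known reaction types are iodine(III) oxidation of p-alkylphenols to p-quinone methides and the hydrative cyclisation of 8–8-linked bis-quinone methides to 2,5-diaryltetrahydrofuran lignans.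

## Compound list

1 | resorcinol | Oc1cccc(O)c1 | starting material
2 | acetic acid | CC(=O)O | starting material
3 | 1-(2,4-dihydroxyphenyl)ethan-1-one | CC(=O)c1ccc(O)cc1O | intermediate
4 | 4-bromophenol | Oc1ccc(Br)cc1 | starting material
5 | bis(4-bromophenoxy)di-tert-butylsilane | CC(C)(C)[Si](Oc1ccc(Br)cc1)(Oc1ccc(Br)cc1)C(C)(C)C | intermediate
6 | dilithio silane, di-tert-butylbis(4-lithiophenoxy)silane | [Li]c1ccc(O[Si](C(C)(C)C)(C(C)(C)C)Oc2ccc([Li])cc2)cc1 | intermediate (not isolated)
7 | 4,4'-[(di-tert-butylsilanediyl)bis(oxy)]dibenzaldehyde | CC(C)(C)[Si](Oc1ccc(C=O)cc1)(Oc1ccc(C=O)cc1)C(C)(C)C | intermediate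
8 | (2E,2'E)-3,3'-{[(di-tert-butylsilanediyl)bis(oxy)]di-4,1-phenylene}bis[1-(2,4-dihydroxyphenyl)prop-2-en-1-one] | CC(C)(C)[Si](Oc1ccc(/C=C/C(=O)c2ccc(O)cc2O)cc1)(Oc1ccc(/C=C/C(=O)c2ccc(O)cc2O)cc1)C(C)(C)C | intermediate
9 | silylene-bridged cyclobutane: compound 10 with its two 4-hydroxyphenyl oxygens joined by a tBu2Si bridge (cis-diaryl, cis-diaroyl, aryl/aroyl trans) | O=C(c1ccc(O)cc1O)[C@@H]1[C@H](C(=O)c2ccc(O)cc2O)[C@@H](c2ccc3cc2)[C@H]1c1ccc(O[Si](C(C)(C)C)(C(C)(C)C)O3)cc1 | intermediate (not isolated)
10 | [(1R,2S,3R,4S)-3,4-bis(4-hydroxyphenyl)cyclobutane-1,2-diyl]bis[(2,4-dihydroxyphenyl)methanone], meso, aroyls cis, aryls cis, aryl/aroyl trans | O=C(c1ccc(O)cc1O)[C@@H]1[C@H](C(=O)c2ccc(O)cc2O)[C@@H](c2ccc(O)cc2)[C@H]1c1ccc(O)cc1 | intermediate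
11 | bis-quinone methide: (2R,3S)-1,4-bis(2,4-dihydroxyphenyl)-2,3-bis[(4-oxocyclohexa-2,5-dien-1-ylidene)methyl]butane-1,4-dione, meso | O=C1C=CC(C=C1)=C[C@H](C(=O)c1ccc(O)cc1O)[C@H](C(=O)c1ccc(O)cc1O)C=C1C=CC(=O)C=C1 | intermediate (not isolated)
12 | [(2R,3R,4S,5S)-2,5-bis(4-hydroxyphenyl)oxolane-3,4-diyl]bis[(2,4-dihydroxyphenyl)methanone], meso, 2,3-trans, 3,4-cis, 4,5-trans | O=C(c1ccc(O)cc1O)[C@@H]1[C@H](C(=O)c2ccc(O)cc2O)[C@@H](c2ccc(O)cc2)O[C@H]1c1ccc(O)cc1 | target

## Step count and risks

Total steps: 6. Longest linear sequence: 5 (4 → 5 → 7 → 8 → 10 → 12).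

**Step 6 (the proposed new reaction).** Possible failures are p-quinol formation without C–C cleavage, capture of 11 by the chelated 2'-OH to give a 3,3'-biflavanone, or tautomerisation of 11 to the bis-arylidene diketone with loss of the C3/C4 configuration. The fallback uses known chemistry only; it sets out from 7 and 3 and comes back at 12. Fluoride cleavage of 7 (HF·pyridine) gives 4-hydroxybenzaldehyde F5, and acid Claisen–Schmidt condensation of this with 3 gives isoliquiritigenin F6. One-electron phenol oxidation of F6 (Ag2O, or horseradish peroxidase/H2O2, aqueous acetone) then effects the classical 8–8 radical coupling to a bis-quinone methide that is captured by water, as in biomimetic syntheses of 2,5-diaryltetrahydrofuran lignans. This coupling is not diastereoselective, so 12 must be separated from its diastereomers by preparative HPLC.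

**Step 5 (photocycloaddition).** Possible failures are E/Z isomerisation, flavanone closure, or a weak stereochemical outcome with the free 2'-hydroxy ketone. The fallback sets out from 8 and comes back at 10. Peracetylation (Ac2O, pyridine) gives the tetraacetate of 8 F3, which has no 2'-OH and therefore no excited-state proton transfer or flavanone closure. Thioxanthone-sensitised irradiation (405 nm, MeCN, 5 mM) then gives the strapped cyclobutane tetraacetate F4, and HF·pyridine followed by NH3/MeOH at 0 °C removes the strap and the acetates to give 10.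

**Step 4 (double condensation with the silyl strap intact).** The possible failure is acid cleavage of the aryl silyl ether. The fallback sets out from 3 and comes back at 8. CuBr2 α-bromination of 3 (EtOAc/CHCl3, reflux) gives 2-bromo-1-(2,4-dihydroxyphenyl)ethan-1-one F1. Treatment with PPh3 and then aqueous Na2CO3 gives the stabilised ylide 1-(2,4-dihydroxyphenyl)-2-(triphenyl-λ5-phosphanylidene)ethan-1-one F2. Double Wittig olefination of 7 with F2 (toluene, 90 °C) gives 8 under neutral conditions with E selectivity.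

## Further compounds

F1 | step 4 | 2-bromo-1-(2,4-dihydroxyphenyl)ethan-1-one | O=C(CBr)c1ccc(O)cc1O
F2 | step 4 | 1-(2,4-dihydroxyphenyl)-2-(triphenyl-λ5-phosphanylidene)ethan-1-one | O=C(C=P(c1ccccc1)(c1ccccc1)c1ccccc1)c1ccc(O)cc1O
F3 | step 5 | tetraacetate of 8 | CC(=O)Oc1ccc(C(=O)/C=C/c2ccc(O[Si](C(C)(C)C)(C(C)(C)C)Oc3ccc(/C=C/C(=O)c4ccc(OC(C)=O)cc4OC(C)=O)cc3)cc2)c(OC(C)=O)c1
F4 | step 5 | tetraacetate of 9 | CC(=O)Oc1ccc(C(=O)[C@@H]2[C@H](C(=O)c3ccc(OC(C)=O)cc3OC(C)=O)[C@@H](c3ccc4cc3)[C@H]2c2ccc(O[Si](C(C)(C)C)(C(C)(C)C)O4)cc2)c(OC(C)=O)c1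
F5 | step 6 | 4-hydroxybenzaldehyde | O=Cc1ccc(O)cc1
F6 | step 6 | isoliquiritigenin, (E)-1-(2,4-dihydroxyphenyl)-3-(4-hydroxyphenyl)prop-2-en-1-one | O=C(/C=C/c1ccc(O)cc1)c1ccc(O)cc1O
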